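Cuts (benzofuran numbering O1, C2, C3, C3a–C7a): first the angelate acyl–O bond on the C5 side chain, then the bond between the vinyl carbon and the ester carbon (the CO2Me carbon is traded for boron), then the C3 acetate, then the ring bond C2–C3, and last the O1–propargyl and aryl–CHO bonds.
Enabling feature: in the dihydrofuran ring, C3 is a carbinol carbon homoallylic to the exocyclic =CH2, and the allylic carbon C2 between them carries the ring oxygen O1. C2, the carboxyl-bearing vinyl carbon and =CH2 are therefore the three carbons of an aryl allenyl ether O1–CH=C=CH2, and C3 is the formyl carbon of a salicylaldehyde, so the five-membered ring can be closed at C2–C3 by carbonyl allylation.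
Forward: the benzene ring is bought as 4'-(benzyloxy)acetophenone. The side-chain carbinol is set and silylated, the phenol is freed, ortho-formylated and O-propargylated, the propargyl ether is isomerised to the allenyl ether while the aldehyde rests as its dimethyl acetal, and a copper-boryl cyclisation closes the dihydrofuran ring.
Endgame: the C3 hydroxyl is acetylated, boron is exchanged for CO2Me by oxidative carbonylation, the silyl ether is removed and the angelate is attached last.
Stereochemistry: the side-chain (S) centre comes from asymmetric transfer hydrogenation. C2 and C3 (2S,3S, cis) arise together in the cyclisation, cis from the bridged transition state and the absolute sense from the chiral ligand on copper. The Z alkene is bought with angelic acid.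

Key step: step 8

Assumption: precedent does not tell which antipode of the bisphosphine leads to the (2S,3S) series for this substrate class; both antipodes of DTBM-SEGPHOS are equally available, and the choice is fixed on the first cyclisation product, where the fixed (S) side-chain centre turns the facial outcome into a diastereomer question.

Step 1
Reactants: 1 4'-(benzyloxy)acetophenone
Product: 2 (S)-1-[4-(benzyloxy)phenyl]ethanol
Conditions: RuCl[(S,S)-TsDPEN](p-cymene) (0.5 mol%), HCO2H–Et3N (5:2), EtOAc, 30 °C
Reagents that add atoms: none
Why: Noyori asymmetric transfer hydrogenation, in which the (S,S)-configured ruthenium hydride reduces aryl methyl ketones to the (S)-carbinols through its ordered six-membered outer-sphere transition state, and formic acid as the hydrogen source makes the reduction irreversible so that the electron-rich carbinol should not lose enantiopurity.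

Step 2
Reactants: 2 (S)-1-[4-(benzyloxy)phenyl]ethanol
Product: 3 (S)-1-(benzyloxy)-4-[1-(tert-butyldimethylsilyloxy)ethyl]benzene
Conditions: TBSCl, imidazole, DMF, 0 °C to rt
Reagents that add atoms: tert-butyldimethylsilyl chloride, CC(C)(C)[Si](C)(C)Cl
Why: Imidazole-promoted silylation of a secondary alcohol takes place at oxygen under mildly basic conditions, so the ionisable p-alkoxybenzylic C–O bond and with it the (S) centre are not touched.

Step 3
Reactants: 3 (S)-1-(benzyloxy)-4-[1-(tert-butyldimethylsilyloxy)ethyl]benzene
Product: 4 (S)-4-[1-(tert-butyldimethylsilyloxy)ethyl]phenol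
Conditions: H2 (1 atm), Pd/C (10 wt% Pd), EtOAc, rt
Reagents that add atoms: none
Why: Catalytic hydrogenolysis should cleave the unhindered primary benzylic CH2–OAr bond far faster than the hindered secondary benzylic silyl ether, and ethyl acetate is preferred to an alcohol solvent because Pd/C in alcohols can strip silyl ethers.

Step 4
Reactants: 4 (S)-4-[1-(tert-butyldimethylsilyloxy)ethyl]phenol
Product: 6 5-[(S)-1-(tert-butyldimethylsilyloxy)ethyl]-2-hydroxybenzaldehyde, via salicyl alcohol 5 (not isolated)
Conditions: MgCl2 (anhydrous), Et3N, (CH2O)n, THF, reflux; cold aq. NH4Cl work-up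
Reagents that add atoms: paraformaldehyde (reacts as formaldehyde), C=O
Why: Casnati–Skattebøl ortho-formylation, in which the magnesium phenoxide delivers coordinated formaldehyde only to an ortho carbon to give 5 as its magnesium salt and a second formaldehyde oxidises it by Oppenauer-type hydride transfer, the para position being blocked, the two ortho positions being equivalent and silyloxide being too poor a leaving group for quinone methide formation at this temperature.

Step 5
Reactants: 6 5-[(S)-1-(tert-butyldimethylsilyloxy)ethyl]-2-hydroxybenzaldehyde; 7 propargyl bromide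
Product: 8 5-[(S)-1-(tert-butyldimethylsilyloxy)ethyl]-2-(prop-2-ynyloxy)benzaldehyde
Conditions: K2CO3, DMF, rt
Reagents that add atoms: none
Why: Williamson ether synthesis by SN2 attack of the acidic salicylaldehyde phenoxide on a primary propargylic bromide, with a carbonate base too weak to isomerise the alkyne or to harm the non-enolisable aldehyde and the silyl ether.

Step 6
Reactants: 8 5-[(S)-1-(tert-butyldimethylsilyloxy)ethyl]-2-(prop-2-ynyloxy)benzaldehyde
Product: 9 the dimethyl acetal of 8
Conditions: HC(OMe)3, PPTS (5 mol%), MeOH, rt; Et3N quench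
Reagents that add atoms: trimethyl orthoformate, COC(OC)OC; methanol, CO
Why: Acid-catalysed acetalisation driven by the orthoformate as water scavenger masks the formyl group, which under the tert-butoxide of the next step would be open to Favorskii-type addition of the terminal acetylide and to Cannizzaro or Tishchenko pathways, while PPTS is too weak an acid to solvolyse the benzylic silyl ether.

Step 7
Reactants: 9 the dimethyl acetal of 8
Product: 11 5-[(S)-1-(tert-butyldimethylsilyloxy)ethyl]-2-(propa-1,2-dienyloxy)benzaldehyde, via allenyl ether acetal 10 (not isolated)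
Conditions: KOtBu (20 mol%), THF, 0 °C to rt; then aq. citrate buffer (pH 4), rt
Reagents that add atoms: water, O
Why: The base-catalysed prototropic propargyl-to-allenyl ether rearrangement is the standard entry to aryloxyallenes, and the following specific-acid hydrolysis is selective because the aromatic dimethyl acetal ionises to an ortho-alkoxy-stabilised oxocarbenium ion orders of magnitude faster than an aryl allenyl ether is protonated at carbon, so that pH 4 should free the aldehyde and spare the allene and the silyl ether.

Step 8
Reactants: 11 5-[(S)-1-(tert-butyldimethylsilyloxy)ethyl]-2-(propa-1,2-dienyloxy)benzaldehyde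
Product: 15 (2S,3S)-5-[(S)-1-(tert-butyldimethylsilyloxy)ethyl]-2-[1-(pinacolatoboryl)vinyl]-2,3-dihydrobenzofuran-3-ol (cis), via allylcopper species 12 (not isolated), via copper alkoxide 13 (not isolated), via O-boryl ether 14 (not isolated)
Conditions: CuCl (5 mol%), DTBM-SEGPHOS (6 mol%, antipode giving the 2S,3S alcohol), NaOtBu (20 mol%), B2pin2 (1.2 equiv), THF, 0 °C to rt; then pH 7 phosphate buffer
Reagents that add atoms: bis(pinacolato)diboron, CC1(C)OB(OC1(C)C)B1OC(C)(C)C(C)(C)O1 (the copper in 12 and 13 belongs to the catalyst CuCl, Cl[Cu])
Why: Proposed new method: CuOtBu formed from CuCl and NaOtBu is borylated by B2pin2, and the ligated Cu–Bpin should add syn across the unsubstituted terminal C=C of the aryloxyallene from the side of the hydrogen on the oxygen-bearing allene carbon, boron going to the central carbon and copper to CH2, to give (Z)-allylcopper 12; its oxygen-bearing γ-carbon attacks the ortho formyl carbon to give copper alkoxide 13, B2pin2 converts 13 into boryl ether 14 with return of Cu–Bpin, and the aqueous work-up frees alcohol 15. The closest known reaction type is the intermolecular copper-catalysed enantioselective borylative coupling of monosubstituted allenes with aldehydes and ketones through 2-borylallylcopper species, together with copper-catalysed couplings in which alkoxyallene-derived allylcopper species attack carbonyl groups through their oxygen-bearing carbon, and an O-allenyl salicylaldehyde has been used in neither. The dihydrofuran ring closes by 5-exo-trig attack on the C=O group with formation of C2–C3, inside a six-membered Cu–O-bridged array that shares this forming bond. The cis relation of C2 and C3 is set by that fused array: in 12 the aryloxy group is pseudo-axial, the short flat tether O1–C7a–C3a then reaches the formyl carbon only when the aryl group on that carbon is pseudo-equatorial, and this places the carbonyl oxygen and the borylvinyl carbon on the same face, whereas a trans closure would need a torsion of roughly 100° inside the six-membered array. The absolute sense (2S,3S) is set for both centres at once by the chiral bisphosphine on copper, which decides which aldehyde face meets the γ-carbon, the distant (S)-silyloxyethyl centre being a spectator. The step needs allene insertion ahead of aldehyde borylation, γ- ahead of α-attack and freedom from protonation and conjugate borylation, which the substrate secures because the unhindered electron-rich terminal C=C is the faster acceptor for Cu–B, the tether makes γ-attack a five-ring closure while α-attack would give a seven-membered ring, no proton source is present, and boron stands in for the ester so that no acrylate is exposed to Cu–B.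

Step 9
Reactants: 15 (2S,3S)-5-[(S)-1-(tert-butyldimethylsilyloxy)ethyl]-2-[1-(pinacolatoboryl)vinyl]-2,3-dihydrobenzofuran-3-ol
Product: 16 (2S,3S)-5-[(S)-1-(tert-butyldimethylsilyloxy)ethyl]-2-[1-(pinacolatoboryl)vinyl]-2,3-dihydrobenzofuran-3-yl acetate
Conditions: Ac2O, pyridine, DMAP (5 mol%), CH2Cl2, 0 °C
Reagents that add atoms: acetic anhydride, CC(=O)OC(C)=O
Why: DMAP-catalysed acyl transfer acetylates the secondary benzylic hydroxyl at oxygen with retention at C3, it is done before the ester carbon arrives so that the cis hydroxyl cannot close onto it to an α-methylene lactone, and the weak base and low temperature should avoid loss of acetic acid to the benzofuran.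

Step 10
Reactants: 16 (2S,3S)-5-[(S)-1-(tert-butyldimethylsilyloxy)ethyl]-2-[1-(pinacolatoboryl)vinyl]-2,3-dihydrobenzofuran-3-yl acetate
Product: 17 methyl 2-{(2S,3S)-3-acetoxy-5-[(S)-1-(tert-butyldimethylsilyloxy)ethyl]-2,3-dihydrobenzofuran-2-yl}acrylate
Conditions: Pd(OAc)2 (5 mol%), PPh3 (10 mol%), p-benzoquinone (1.5 equiv), CO (1 atm), MeOH–THF, rt
Reagents that add atoms: carbon monoxide, [C-]#[O+]; methanol, CO
Why: Oxidative alkoxycarbonylation of an organoboronate under divalent palladium catalysis is known for aryl and alkenyl pinacol boronates, and here base-free boron-to-palladium transmetalation, CO insertion and methanolysis should give the acrylate while benzoquinone returns zerovalent palladium quickly to the divalent state, so that at room temperature the acetate, the silyl ether and the centres C2 and C3 stay untouched.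

Step 11
Reactants: 17 methyl 2-{(2S,3S)-3-acetoxy-5-[(S)-1-(tert-butyldimethylsilyloxy)ethyl]-2,3-dihydrobenzofuran-2-yl}acrylate
Product: 18 methyl 2-{(2S,3S)-3-acetoxy-5-[(S)-1-hydroxyethyl]-2,3-dihydrobenzofuran-2-yl}acrylate
Conditions: Bu4NF–AcOH (1:1), THF, 0 °C to rt
Reagents that add atoms: none
Why: Fluoride-induced desilylation is driven by the Si–F bond, and the acetic acid buffer removes the basicity that would cleave the acetate, eliminate acetic acid across C2–C3 or add to the acrylate, while the medium remains too weakly acidic to ionise the p-alkoxybenzylic carbinol, so the (S) centre is kept.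

Step 12
Reactants: 18 methyl 2-{(2S,3S)-3-acetoxy-5-[(S)-1-hydroxyethyl]-2,3-dihydrobenzofuran-2-yl}acrylate; 19 angelic acid, (Z)-2-methylbut-2-enoic acid
Product: 21 methyl 2-{(2S,3S)-3-acetoxy-5-[(S)-1-((Z)-2-methylbut-2-enoyloxy)ethyl]-2,3-dihydrobenzofuran-2-yl}acrylate (CNP0168827.1), via mixed anhydride 20 (not isolated)
Conditions: 19, 2,4,6-trichlorobenzoyl chloride, Et3N, toluene, rt; then 18, toluene, 60–70 °C (no DMAP)
Reagents that add atoms: 2,4,6-trichlorobenzoyl chloride, O=C(Cl)c1c(Cl)cc(Cl)cc1Cl (its aroyl group is held only in 20 and is absent from 21)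
Why: Yamaguchi esterification run without a nucleophilic pyridine catalyst, in which the alcohol attacks the unhindered angeloyl carbonyl of 20, the carbinol C–O bond is not broken so that (S) is retained, and the absence of DMAP removes the addition–elimination path by which angelates isomerise to tiglates.

Compound list
1 | 4'-(benzyloxy)acetophenone | CC(=O)c1ccc(OCc2ccccc2)cc1 | starting material
2 | (S)-1-[4-(benzyloxy)phenyl]ethanol | C[C@H](O)c1ccc(OCc2ccccc2)cc1 | intermediate
3 | (S)-1-(benzyloxy)-4-[1-(tert-butyldimethylsilyloxy)ethyl]benzene | C[C@H](O[Si](C)(C)C(C)(C)C)c1ccc(OCc2ccccc2)cc1 | intermediate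
4 | (S)-4-[1-(tert-butyldimethylsilyloxy)ethyl]phenol | C[C@H](O[Si](C)(C)C(C)(C)C)c1ccc(O)cc1 | intermediate
5 | 4-[(S)-1-(tert-butyldimethylsilyloxy)ethyl]-2-(hydroxymethyl)phenol, present as its magnesium salt, not isolated | C[C@H](O[Si](C)(C)C(C)(C)C)c1ccc(O)c(CO)c1 | intermediate
6 | 5-[(S)-1-(tert-butyldimethylsilyloxy)ethyl]-2-hydroxybenzaldehyde | C[C@H](O[Si](C)(C)C(C)(C)C)c1ccc(O)c(C=O)c1 | intermediate
7 | propargyl bromide | C#CCBr | starting material
8 | 5-[(S)-1-(tert-butyldimethylsilyloxy)ethyl]-2-(prop-2-ynyloxy)benzaldehyde | C[C@H](O[Si](C)(C)C(C)(C)C)c1ccc(OCC#C)c(C=O)c1 | intermediate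
9 | dimethyl acetal of 8 | C[C@H](O[Si](C)(C)C(C)(C)C)c1ccc(OCC#C)c(C(OC)OC)c1 | intermediate
10 | dimethyl acetal of 11 (allenyl ether acetal), not isolated | C[C@H](O[Si](C)(C)C(C)(C)C)c1ccc(OC=C=C)c(C(OC)OC)c1 | intermediate
11 | 5-[(S)-1-(tert-butyldimethylsilyloxy)ethyl]-2-(propa-1,2-dienyloxy)benzaldehyde | C[C@H](O[Si](C)(C)C(C)(C)C)c1ccc(OC=C=C)c(C=O)c1 | intermediate
12 | (Z)-[3-aryloxy-2-(pinacolatoboryl)allyl]copper, bisphosphine on copper omitted, not isolated | C[C@H](O[Si](C)(C)C(C)(C)C)c1ccc(O/C=C(\C[Cu])B2OC(C)(C)C(C)(C)O2)c(C=O)c1 | intermediate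
13 | copper (2S,3S)-alkoxide of 15, bisphosphine on copper omitted, not isolated | C=C(B3OC(C)(C)C(C)(C)O3)[C@@H]1Oc2ccc([C@H](C)O[Si](C)(C)C(C)(C)C)cc2[C@@H]1O[Cu] | intermediate
14 | O-(pinacolatoboryl) ether of 15, not isolated | C=C(B3OC(C)(C)C(C)(C)O3)[C@@H]1Oc2ccc([C@H](C)O[Si](C)(C)C(C)(C)C)cc2[C@@H]1OB3OC(C)(C)C(C)(C)O3 | intermediate
15 | (2S,3S)-5-[(S)-1-(tert-butyldimethylsilyloxy)ethyl]-2-[1-(pinacolatoboryl)vinyl]-2,3-dihydrobenzofuran-3-ol (cis) | C=C(B3OC(C)(C)C(C)(C)O3)[C@@H]1Oc2ccc([C@H](C)O[Si](C)(C)C(C)(C)C)cc2[C@@H]1O | intermediate
16 | acetate of 15 | C=C(B3OC(C)(C)C(C)(C)O3)[C@@H]1Oc2ccc([C@H](C)O[Si](C)(C)C(C)(C)C)cc2[C@@H]1OC(C)=O | intermediate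
17 | methyl 2-{(2S,3S)-3-acetoxy-5-[(S)-1-(tert-butyldimethylsilyloxy)ethyl]-2,3-dihydrobenzofuran-2-yl}acrylate | C=C(C(=O)OC)[C@@H]1Oc2ccc([C@H](C)O[Si](C)(C)C(C)(C)C)cc2[C@@H]1OC(C)=O | intermediate
18 | methyl 2-{(2S,3S)-3-acetoxy-5-[(S)-1-hydroxyethyl]-2,3-dihydrobenzofuran-2-yl}acrylate | C=C(C(=O)OC)[C@@H]1Oc2ccc([C@H](C)O)cc2[C@@H]1OC(C)=O | intermediate
19 | angelic acid, (Z)-2-methylbut-2-enoic acid | C/C=C(/C)C(=O)O | starting material
20 | angelic 2,4,6-trichlorobenzoic mixed anhydride, not isolated | C/C=C(/C)C(=O)OC(=O)c1c(Cl)cc(Cl)cc1Cl | intermediate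
21 | CNP0168827.1, methyl 2-{(2S,3S)-3-acetoxy-5-[(S)-1-((Z)-2-methylbut-2-enoyloxy)ethyl]-2,3-dihydrobenzofuran-2-yl}acrylate | C=C(C(=O)OC)[C@@H]1Oc2ccc([C@H](C)OC(=O)/C(C)=C\C)cc2[C@@H]1OC(C)=O | target

Total step count: 12. Longest linear sequence: 12 steps (1 to 21); 7 and 19 are bought and enter at steps 5 and 12.

Steps most likely to fail

Step 8 (the labelled step). The cyclisation may suffer from four processes:
- direct borylation of the formyl group;
- Cu–B insertion with the reverse orientation followed by expulsion of aryloxide;
- slow release of copper from the boron-chelated alkoxide;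
- poor facial selectivity.

The fallback uses known chemistry, sets out from 11 and returns at 15. It replaces the catalytic allylcopper with a stoichiometric allylboronate. Palladium-catalysed diboration of the terminal allene C=C (B2pin2, Pd(dba)2, catalytic 3-iodo-2-methylcyclohex-2-enone, toluene, 80 °C) gives the (Z)-2,3-bis(pinacolatoboryl)prop-1-enyl aryl ether F1, whose γ-carbon is again the oxygen-bearing one. Thermal intramolecular allylboration through the closed six-membered transition state forms C2–C3 with the same cis preference but without control of the absolute sense. It gives 14 beside the (2R,3R)-configured O-boryl ether F2. Aqueous work-up then gives 15 beside the (2R,3R)-configured boryl alcohol F3. The (S) side-chain centre makes this pair diastereomeric, so 15 is secured by preparative HPLC and goes on to step 9.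

Step 10. Transmetalation of the hindered 1,1-disubstituted alkenyl boronate may be slow. Three processes could then take over:
- protodeboronation in methanol;
- β-aryloxy elimination at the alkenylpalladium stage with opening of the ring;
- ionisation of the allylic C2–O1 bond by zerovalent palladium with loss of the cis relation.

The fallback sets out from 15 and returns at 17. Boron is first exchanged for iodine, and the ester carbon is then brought in by a carbonylation that starts with oxidative addition to a carbon–iodine bond. Iododeboronation of 15 (aq. NaOH, iodine, THF, 0 °C) is carried out before the base-labile acetate is present and gives the cis-2-(1-iodovinyl)dihydrobenzofuranol F4. Acetylation under the conditions of step 9 gives the iodovinyl acetate F5. Methoxycarbonylation (PdCl2(PPh3)2, CO 1 atm, MeOH, iPr2NEt, rt to 40 °C) gives 17.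

Step 12. During the prolonged heating, three processes may compete:
- Z-to-E isomerisation of the activated angeloyl unit;
- ionisation of the p-alkoxybenzylic carbinol, with racemisation or dehydration;
- amine-induced loss of acetic acid across C2–C3 with aromatisation.

The fallback sets out from 18 and returns at 21. It builds the Z alkene on the ester instead of carrying it through an acylation. Commercial ethyl 2-[bis(2,2,2-trifluoroethoxy)phosphoryl]propanoate is saponified (LiOH, THF–H2O, 0 °C) to 2-[bis(2,2,2-trifluoroethoxy)phosphoryl]propanoic acid F6. This acid has no alkene to isomerise and is coupled with 18 in the cold (EDC·HCl, catalytic DMAP, CH2Cl2, 0 °C) to give the phosphonopropanoate ester F7. Still–Gennari olefination (KHMDS, 18-crown-6, THF, −78 °C, then acetaldehyde) should give 21 with kinetic Z selectivity.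

Further compounds
F1 | step 8 | 5-[(S)-1-(tert-butyldimethylsilyloxy)ethyl]-2-[(Z)-2,3-bis(pinacolatoboryl)prop-1-enyloxy]benzaldehyde | C[C@H](O[Si](C)(C)C(C)(C)C)c1ccc(O/C=C(\CB2OC(C)(C)C(C)(C)O2)B2OC(C)(C)C(C)(C)O2)c(C=O)c1
F2 | step 8 | (2R,3R) ring diastereomer of O-boryl ether 14, side chain (S) | C=C(B3OC(C)(C)C(C)(C)O3)[C@H]1Oc2ccc([C@H](C)O[Si](C)(C)C(C)(C)C)cc2[C@H]1OB3OC(C)(C)C(C)(C)O3
F3 | step 8 | (2R,3R) ring diastereomer of boryl alcohol 15, side chain (S) | C=C(B3OC(C)(C)C(C)(C)O3)[C@H]1Oc2ccc([C@H](C)O[Si](C)(C)C(C)(C)C)cc2[C@H]1O
F4 | step 10 | cis-(2R,3S)-5-[(S)-1-(tert-butyldimethylsilyloxy)ethyl]-2-(1-iodovinyl)-2,3-dihydrobenzofuran-3-ol, same spatial arrangement as 15 (the C2 descriptor changes by priority only) | IC(=C)[C@@H]1Oc2ccc([C@H](C)O[Si](C)(C)C(C)(C)C)cc2[C@@H]1O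
F5 | step 10 | acetate of F4 | IC(=C)[C@@H]1Oc2ccc([C@H](C)O[Si](C)(C)C(C)(C)C)cc2[C@@H]1OC(C)=O
F6 | step 12 | 2-[bis(2,2,2-trifluoroethoxy)phosphoryl]propanoic acid (racemic) | CC(C(=O)O)P(=O)(OCC(F)(F)F)OCC(F)(F)F
F7 | step 12 | ester of 18 with F6, both epimers at the phosphonate-bearing carbon | C=C(C(=O)OC)[C@@H]1Oc2ccc([C@H](C)OC(=O)C(C)P(=O)(OCC(F)(F)F)OCC(F)(F)F)cc2[C@@H]1OC(C)=O
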